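Readings and results were computed with constants of no real substance.

The easy step in my reply to you was a division: at 0.2 mol% of pre-initiator, south-east and south each held 500 monomers per pre-initiator, a number I called the ration (the usual term is target degree of polymerisation).

all flasks: pre-initiator 0.2 mol%

| run | free monomer | remark | time |
|---|---|---|---|
| ochre | 0.040 M | run made earlier |  |
| violet | 0.11 M | run made earlier |  |
| grey | 0.19 M | run made earlier |  |
| south-east | 0.050 M |  | 4.0 min |
| south | 0.20 M |  | 4.0 min |

- ochre (time / min: monomer in chains / %, free monomer / %): 0.500: 0.7, 99.0; 1.00: 2.0, 94.7; 1.50: 4.6, 89.9; 2.50: 15.8, 77.0; 3.00: 21.4, 69.3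
- violet (time / min: monomer in chains / %, free monomer / %): 0.250: 0, 98.6; 0.417: 1.3, 97.6; 0.833: 5.0, 92.2; 1.33: 15.5, 80.0; 3.00: 64.9, 29.0
- grey (time / min: monomer in chains / %, free monomer / %): 0.500: 3.0, 93.8; 1.00: 19.5, 78.5; 1.50: 40.7, 55.6; 2.50: 74.6, 20.0; 3.00: 84.7, 10.0

(each reading ± 0.5 percentage points)

- which of the two ends with the longer chains by the average number of monomer units in a chain (chains begun, living or dead) ("neither" if they lie within 10 %) (south-east / south / neither)
- average number of monomer units in a chain (chains begun, living or dead) at the end, south-east
- average number of monomer units in a chain (chains begun, living or dead) at the end, south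

- the average divides the monomer in chains by the number of chains begun, living and dead together
- what was read earlier has a scatter of 0.5 percentage points, one standard deviation
- the earlier runs do not show the number of chains; that part of a forecast is a guess

You wanted a quick number and your hunch was south. I took each pre-initiator to begin a single chain, so I reckoned the average length as the ration times the share of the charge in chains, divided by the fraction of pre-initiator that had begun a chain. The runs did not show that fraction, so I gave the lower estimate found by setting it to one.

For the shares, I scaled the logarithm of the free monomer with the charge and with time squared. Scaling the ochre run to 4.0 min, I reckoned 44.3 % free in south-east, and scaling the grey run, 1.34 % free in south. Keeping each run's split of what had reacted gave 38.9 % and 92.8 % in chains. My lower estimates were therefore 194 for south-east and 464 for south, and taking equal fractions begun, I expected south to be longer by a factor of 2.39.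

The forecast also said south, with 1200 (range 500 to 5000) for south-east and 2200 (1000 to 9000) for south, a factor of 1.83, and my factor was larger than that. It warned: “The absolute size is a guess.”

The flask gave south, with 530 for south-east and 1070 for south, so the forecast stood high by factors of 2.26 and 2.06.

    free monomer + initiator → living end + monomer in chains (k = 16.0 L mol⁻¹ min⁻¹)
    free monomer + living end → monomer in chains + living end, rate k2*[living end]*[free monomer] (k = 8300 L mol⁻¹ min⁻¹)
    free monomer → uncatalysed product (k = 0.0330 min⁻¹)
    pre-initiator ⇌ initiator (K = 29.0, k = 0.280 min⁻¹)

The ration times the shares in chains at the end, 46.3 % in south-east and 92.1 % in south, over these lengths gave fractions begun of 43.6 % in south-east and 43.0 % in south. The neighbouring flask, south charged with 0.12 mol% of pre-initiator, had a ration of 833. With its 85.2 % in chains and south's fraction begun, the reckoning gave 1650. That neighbouring flask gave 1400, a fraction begun of 50.7 %.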